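## Structural features

The target is a dibenzylbutyrolactone lignan. Lignan numbering is used throughout: the γ-butyrolactone is C9′(=O)–O–C9H2–C8–C8′; the α-carbon C8′ carries a 4-hydroxy-3-methoxybenzyl group (C7′H2 and ring B); the β-carbon C8 carries a hydroxy(4-hydroxy-3-methoxyphenyl)methyl group (carbinol C7 and ring A). Three stereocentres stand in a row, C7 (R), C8 (R) and C8′ (R); C8 and C8′ are trans on the ring and C7 lies outside the ring, next to C8. C8′ is α to the carbonyl and can be corrected by enolisation, whereas C8 cannot. C7 is a p-hydroxybenzylic carbinol and is the fragile point: acid ionises it, base converts the free phenol of ring A into a phenoxide that can expel the C7 oxygen as a quinone methide, and hydrogenolysis removes it. The C7 hydroxyl is 1,4 to the carbonyl carbon C9′ and can therefore close an isomeric five-membered lactone (O7–C7–C8–C8′–C9′). The real difficulty is the exocyclic C7 centre, which must be set relative to C8 and in the absolute sense and then kept intact. The plan uses the isomeric lactone deliberately: in the ring O7–C7–C8–C8′–C9′ both C7 and C8 are ring atoms, so their relation becomes a 4,5-cis ring relation. The C7–C8 bond joins two carbons that are both acceptors by nature (an aldehyde carbon and an acrylate β-carbon), and an allylboron reagent unites them by reversing the polarity of the second.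

## Logic of the disconnections

15 ⇒ 14. The two phenolic O–Si bonds are cut. The free p-hydroxybenzylic carbinol should exist only after the last operation, so that every earlier intermediate is free of phenoxide. The forward step must be buffered, cold and close to neutral.

14 ⇒ 13 ⇒ 12. The acyl bond C9′–O9 is cut and the acyl carbon is returned to O7; then the alkyl O–Si bond at C9 is restored. In 13 and 12 the carbinol C7 is a ring atom. Because C8 exchanges its exocyclic partner (C9 in 12 and 13, C7 in 14), the trans relation C8/C8′ of 14 corresponds to the all-cis arrangement in 12 and 13. Three contiguous centres thus become three cis substituents on one ring. The forward acyl shift must run from the strained all-cis ring to the unstrained trans ring without epimerising C8′. It must also be started by freeing only the C9 oxygen: a global fluoride treatment of 12 would produce the ring A phenoxide while C7 still carries an acyloxy leaving group, which is the ideal arrangement for quinone methide formation. Two classes of silyl ether are therefore needed (aryl triisopropylsilyl, alkyl tert-butyldimethylsilyl). No base equilibration of C8′ is planned.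

12 ⇒ 9 + 11. The bond between C7′ and ring B is cut (with the C8′–H bond). This exposes an α-methylene lactone, which is the native product of a carbonyl allylation with a 2-alkoxycarbonyl allyl unit, and makes the route convergent. The forward step must be a conjugate arylation under nearly neutral conditions, and the enolate must be protonated at C8′ from the face opposite the two cis substituents.

11 ⇒ 10. One phenolic O–Si bond is cut; the same silyl group as on ring A is used so that both fall together at the end.

9 ⇒ 2 + 7 (through 8). The C7–C8 bond and the lactone bond O7–C9′ are cut. Two achiral fragments remain, and the forward step creates both stereocentres and the ring at once. It demands geometric purity of 7 (CH2OSi cis to CH2B), a catalyst that selects the re face of 2, and an acid weak enough not to ionise the new benzylic C–O bond.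

7 ⇒ 6 ⇒ 5 ⇒ 3 + 4. The C–B bond is cut with allylic transposition, then the O-acetyl bond, then the C8–C8′ bond between the acrylate α-carbon and the aldehyde carbon. The gain is two small commercial building blocks. The carbinol centre of 5 and 6 may be racemic because it becomes sp2 in 7; the demand is control of the alkene geometry when acetate leaves.

2 ⇒ 1. One phenolic O–Si bond is cut; the ether must survive aqueous rhodium catalysis and buffered HF, hence triisopropylsilyl.

## Other disconnections considered

Alternative 1: The cut is the C8–C8′ bond together with a temporary C7–C8′ bond. Forward, the allyl diazoacetate A1 would be decomposed by a chiral dirhodium carboxamidate catalyst; the carbene cyclopropanates its own (E)-alkene and gives the bicyclic lactone A2 with the aryl group exo, the target lactone ring closed and C8 set. An oxygen nucleophile would then open the cyclopropane at C7 with inversion, and C8′ would be benzylated trans to the C8 substituent.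
- In favour: asymmetric intramolecular cyclopropanation of allyl diazoacetates is a mature reaction class. The lactone appears at once in its final constitution, so no acyl shift is needed; on this point A2 is better than 9. The late trans-selective enolate alkylation at C8′ is at least the equal of the protonation used in the chosen plan.
- Against: A2 is a cyclopropane with one acceptor only and, through the aryl ester, a weakened donor. The opening therefore needs strong activation, and activation of that strength is likely to proceed by ionisation at C7 and not by clean backside attack, which would lose C7.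
- Comparison: structurally, one centre (C8) comes from the key step and two from later steps, against C7 and C8 together in the chosen plan. Mechanistically, a metal carbene and a demanding invertive substitution stand against one closed chair transition state. The step count, about nine to ten with a diazo transfer, is level with the chosen plan.

Alternative 2: The cut is at the two lactone C–O bonds, C9–O and O–C9′ (oxygen insertion). Forward, a Baeyer–Villiger monooxygenase would insert oxygen into one of the two C(=O)–CH2 bonds of the cyclobutanone A3 and give the β-substituted lactone A4; benzylation of its enolate trans to the C8 substituent and desilylation would complete the target.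
- In favour: the lactone is formed directly with the right constitution (better than the chosen plan, which must move the acyl group). The medium is mild and aqueous, without metals or acid near C7. C8′ would come from a trans-selective alkylation, which is more dependable than a kinetic protonation.
- Against: A3 already contains C7, which needs a separate enantioselective step beforehand. Its two methylene groups are diastereotopic only through that exocyclic centre, so a bulky bis-silylated substrate must fit the enzyme in the matched sense, and acceptance and selectivity would have to be found by screening. The four-membered ring also costs several steps.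
- Comparison: structurally, the key step sets one centre (C8) against two in the chosen plan. Mechanistically, enzyme recognition is less predictable for this substrate than a chair transition state. The step count is likely one or two higher.

Alternative 3: The cut is the C8–C9 bond, with C9 brought in as a silylmethyl radical tethered to the C7 oxygen. Forward, the bromide A5 and a tin hydride would give the silylmethyl radical, which closes 5-exo onto the enoate β-carbon; hydrogen transfer to the α-ester radical gives A6. Tamao oxidation of the C–Si bond and lactonisation of the primary alcohol would follow.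
- In favour: relaying C7 to C8 through a five-membered ring is the same stereochemical idea as in the chosen plan and is equally sound. C9 arrives in the right oxidation state, and the primary alcohol closes the correct lactone kinetically, without a deliberate acyl shift.
- Against: C7 must be made beforehand as a single enantiomer in a carbinol that is both allylic and electron-rich benzylic, hence prone to ionisation. C8′ is set by hydrogen transfer to an acyclic radical with little control (correctable later by equilibration, so no worse in principle than a failed protonation in the chosen plan). Stoichiometric tin is needed. The fluoride and peroxide conditions of the Tamao oxidation endanger aryl silyl ethers and raise the quinone methide problem again.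
- Comparison: structurally, the key step sets C8 only. Mechanistically, a radical chain replaces a polar closed transition state. The step count is clearly higher, about eleven to twelve.

Key step: step 5

Remarks on the chemistry:
- Target configuration: (7R,8R,8′R), which is (3R,4R)-4-[(R)-…] in lactone numbering.
- The enantiomer of the phosphoric acid that exposes the re face of the aldehyde is taken to be (R) by analogy with simple allyl and crotyl pinacol boronates. If the sense proves opposite, the (S)-acid is used without other change.
- Compounds 5 and 6 are racemic; their stereocentre is erased in step 4.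

## Route

Step 1
Reactants: 1 vanillin (4-hydroxy-3-methoxybenzaldehyde)
Product: 2 3-methoxy-4-[(triisopropylsilyl)oxy]benzaldehyde
Conditions: TIPSCl, imidazole, DMF, rt
Reagents that add atoms: chlorotriisopropylsilane, CC(C)[Si](Cl)(C(C)C)C(C)C
Why: Standard phenol silylation; the triisopropylsilyl ether is chosen because it must outlast the aqueous rhodium step and the buffered HF that later removes the alkyl silyl ether.

Step 2
Reactants: 3 (tert-butyldimethylsilyloxy)acetaldehyde; 4 methyl acrylate
Product: 5 methyl 4-[(tert-butyldimethylsilyl)oxy]-3-hydroxy-2-methylidenebutanoate (racemic)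
Conditions: DABCO (1 equiv), 4 (3 equiv), 1,4-dioxane/H2O (1:1), rt
Reagents that add atoms: none
Why: Baylis–Hillman reaction; the amine adds to the acrylate and the resulting enolate attacks the unhindered α-silyloxy aldehyde, forming the C8–C8′ bond. The carbinol centre may be racemic because it becomes sp2 in step 4.

Step 3
Reactants: 5 methyl 4-[(tert-butyldimethylsilyl)oxy]-3-hydroxy-2-methylidenebutanoate
Product: 6 methyl 3-acetoxy-4-[(tert-butyldimethylsilyl)oxy]-2-methylidenebutanoate (racemic)
Conditions: Ac2O, pyridine, DMAP (cat.), CH2Cl2, 0 °C to rt
Reagents that add atoms: acetic anhydride, CC(=O)OC(C)=O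
Why: DMAP-catalysed acylation of a secondary allylic alcohol; the acetate is the leaving group for the allylic borylation.

Step 4
Reactants: 6 methyl 3-acetoxy-4-[(tert-butyldimethylsilyl)oxy]-2-methylidenebutanoate
Product: 7 methyl (E)-4-[(tert-butyldimethylsilyl)oxy]-2-[(4,4,5,5-tetramethyl-1,3,2-dioxaborolan-2-yl)methyl]but-2-enoate (CH2OSi cis to CH2B; vinyl H cis to the ester)
Conditions: B2pin2, CuCl (10 mol %), LiCl, KOAc, DMF, rt
Reagents that add atoms: bis(pinacolato)diboron, CC1(C)OB(OC1(C)C)B1OC(C)(C)C(C)(C)O1
Why: Copper-catalysed allylic borylation of a Baylis–Hillman acetate (SN2′ type): the boryl–copper species places boron on the acrylate methylene and the copper enolate expels acetate. The elimination should put the CH2OSi group trans to the ester, the usual geometry of such trisubstituted enoates.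

Step 5
Reactants: 2 3-methoxy-4-[(triisopropylsilyl)oxy]benzaldehyde; 7 methyl (E)-4-[(tert-butyldimethylsilyl)oxy]-2-[(4,4,5,5-tetramethyl-1,3,2-dioxaborolan-2-yl)methyl]but-2-enoate
Product: 9 (4R,5R)-4-{[(tert-butyldimethylsilyl)oxy]methyl}-5-{3-methoxy-4-[(triisopropylsilyl)oxy]phenyl}-3-methylideneoxolan-2-one (4,5-cis), via open-chain pinacol borate ester 8 (not isolated)
Conditions: (R)-TRIP [(R)-3,3′-bis(2,4,6-triisopropylphenyl)-1,1′-binaphthyl-2,2′-diyl hydrogen phosphate] (10 mol %), 7 (1.2 equiv), 4 Å MS, toluene, 0 °C to rt, then 40 °C
Reagents that add atoms: none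
Why: Brønsted-acid-catalysed allylboration: boron of 7 binds the aldehyde oxygen of 2 and the γ-carbon (normally the acceptor carbon of the acrylate, here the donor, future C8) is delivered to the carbonyl carbon (C7) through a closed six-membered chair of Zimmerman–Traxler type, with the phosphoric acid hydrogen-bonded to a boronate oxygen. The closest known reaction types are the chiral-phosphoric-acid-catalysed allyl- and crotylboration of aromatic aldehydes and the lactone-forming allylboration with 2-alkoxycarbonyl allylboronates. The borate oxygen of 8 then attacks the methyl ester in a 5-exo-trig acyl substitution, releases the methoxyborane and closes the γ-aryl α-methylene lactone. C8 is set relative to C7 by the alkene geometry of 7: the CH2OSi group cis to CH2B sits axial in the chair while the aryl group sits equatorial, which gives the syn adduct and hence the 4,5-cis lactone. C7 is set in the absolute sense by the catalyst, which should expose the re face of the aldehyde and give (R). The step needs γ-selectivity (inherent in the cyclic transition state), syn selectivity (secured by the geometric purity of 7), face selectivity (catalyst) and an intact benzylic C–O bond. The last point is secured by the weakness of the acid and by the para oxygen being a silyl ether, which is a poorer donor than an alkyl ether.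

Step 6
Reactants: 10 2-methoxy-4-(4,4,5,5-tetramethyl-1,3,2-dioxaborolan-2-yl)phenol (4-hydroxy-3-methoxyphenylboronic acid pinacol ester)
Product: 11 triisopropyl[2-methoxy-4-(4,4,5,5-tetramethyl-1,3,2-dioxaborolan-2-yl)phenoxy]silane
Conditions: TIPSCl, imidazole, DMF, rt
Reagents that add atoms: chlorotriisopropylsilane, CC(C)[Si](Cl)(C(C)C)C(C)C
Why: Standard phenol silylation that leaves the pinacol boronate untouched; it suppresses protodeboronation of the electron-rich ring and gives ring B the same protecting group as ring A.

Step 7
Reactants: 9 (4R,5R)-4-{[(tert-butyldimethylsilyl)oxy]methyl}-5-{3-methoxy-4-[(triisopropylsilyl)oxy]phenyl}-3-methylideneoxolan-2-one; 11 triisopropyl[2-methoxy-4-(4,4,5,5-tetramethyl-1,3,2-dioxaborolan-2-yl)phenoxy]silane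
Product: 12 (3R,4R,5R)-4-{[(tert-butyldimethylsilyl)oxy]methyl}-3-{3-methoxy-4-[(triisopropylsilyl)oxy]benzyl}-5-{3-methoxy-4-[(triisopropylsilyl)oxy]phenyl}oxolan-2-one (all-cis)
Conditions: [Rh(OH)(cod)]2 (3 mol %), 11 (2 equiv), Et3N (1 equiv), 1,4-dioxane/H2O (10:1), 50 °C
Reagents that add atoms: none
Why: Rhodium-catalysed conjugate addition of an arylboronate (Hayashi–Miyaura type) to the exocyclic acrylate: the aryl–rhodium species adds to the methylene terminus and water protonates the rhodium enolate at C8′. Protonation should come from the face opposite the cis CH2OSi and aryl groups, which places the new benzyl group on their face (all-cis, C8′ = R); the nearly neutral medium spares the lactone and the aryl silyl ethers.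

Step 8
Reactants: 12 (3R,4R,5R)-4-{[(tert-butyldimethylsilyl)oxy]methyl}-3-{3-methoxy-4-[(triisopropylsilyl)oxy]benzyl}-5-{3-methoxy-4-[(triisopropylsilyl)oxy]phenyl}oxolan-2-one
Product: 14 (3R,4R)-4-[(R)-hydroxy{3-methoxy-4-[(triisopropylsilyl)oxy]phenyl}methyl]-3-{3-methoxy-4-[(triisopropylsilyl)oxy]benzyl}oxolan-2-one (3,4-trans), via all-cis hydroxymethyl lactone 13 (not isolated)
Conditions: HF·pyridine, pyridine, THF, 0 °C to rt; Me3SiOMe; evaporation; then DBU (0.2 equiv), CH2Cl2, 0 °C to rt
Reagents that add atoms: none
Why: Buffered acidic fluoride should cleave the primary alkyl silyl ether much faster than the aryl triisopropylsilyl ethers, so no phenoxide arises while C7 still bears an acyloxy group. Base-catalysed translactonisation (O-to-O acyl migration through a bridged tetrahedral intermediate) then moves the acyl group to the primary C9 oxygen, driven by relief of the all-cis strain. No stereocentre is touched; because C8 now has C7 instead of C9 outside the ring, the all-cis lactone becomes the trans lactone.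

Step 9
Reactants: 14 (3R,4R)-4-[(R)-hydroxy{3-methoxy-4-[(triisopropylsilyl)oxy]phenyl}methyl]-3-{3-methoxy-4-[(triisopropylsilyl)oxy]benzyl}oxolan-2-one
Product: 15 (3R,4R)-4-[(R)-hydroxy(4-hydroxy-3-methoxyphenyl)methyl]-3-(4-hydroxy-3-methoxybenzyl)oxolan-2-one, the (7R,8R,8′R) target 5-allohydroxymatairesinol
Conditions: TBAF (2.5 equiv), AcOH (2.5 equiv), THF, 0 °C
Reagents that add atoms: none
Why: Fluoride cleavage of both aryl silyl ethers; the acetic acid buffer keeps the phenoxide concentration low, so that neither quinone methide formation at C7 nor return of the acyl group to O7 should occur.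

## Compound list

1 | vanillin (4-hydroxy-3-methoxybenzaldehyde) | COc1cc(C=O)ccc1O | starting material
2 | 3-methoxy-4-[(triisopropylsilyl)oxy]benzaldehyde | COc1cc(C=O)ccc1O[Si](C(C)C)(C(C)C)C(C)C | intermediate
3 | (tert-butyldimethylsilyloxy)acetaldehyde | O=CCO[Si](C)(C)C(C)(C)C | starting material
4 | methyl acrylate | C=CC(=O)OC | starting material
5 | methyl 4-[(tert-butyldimethylsilyl)oxy]-3-hydroxy-2-methylidenebutanoate (racemic) | C=C(C(=O)OC)C(O)CO[Si](C)(C)C(C)(C)C | intermediate
6 | methyl 3-acetoxy-4-[(tert-butyldimethylsilyl)oxy]-2-methylidenebutanoate (racemic) | C=C(C(=O)OC)C(OC(C)=O)CO[Si](C)(C)C(C)(C)C | intermediate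
7 | methyl (E)-4-[(tert-butyldimethylsilyl)oxy]-2-[(4,4,5,5-tetramethyl-1,3,2-dioxaborolan-2-yl)methyl]but-2-enoate | COC(=O)/C(CB1OC(C)(C)C(C)(C)O1)=C/CO[Si](C)(C)C(C)(C)C | intermediate
8 | methyl (3R,4R)-3-{[(tert-butyldimethylsilyl)oxy]methyl}-4-{3-methoxy-4-[(triisopropylsilyl)oxy]phenyl}-2-methylidene-4-[(4,4,5,5-tetramethyl-1,3,2-dioxaborolan-2-yl)oxy]butanoate (formed in situ) | C=C(C(=O)OC)[C@H](CO[Si](C)(C)C(C)(C)C)[C@@H](OB1OC(C)(C)C(C)(C)O1)c1ccc(O[Si](C(C)C)(C(C)C)C(C)C)c(OC)c1 | intermediate
9 | (4R,5R)-4-{[(tert-butyldimethylsilyl)oxy]methyl}-5-{3-methoxy-4-[(triisopropylsilyl)oxy]phenyl}-3-methylideneoxolan-2-one (4,5-cis) | C=C1C(=O)O[C@@H](c2ccc(O[Si](C(C)C)(C(C)C)C(C)C)c(OC)c2)[C@H]1CO[Si](C)(C)C(C)(C)C | intermediate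
10 | 2-methoxy-4-(4,4,5,5-tetramethyl-1,3,2-dioxaborolan-2-yl)phenol | COc1cc(B2OC(C)(C)C(C)(C)O2)ccc1O | starting material
11 | triisopropyl[2-methoxy-4-(4,4,5,5-tetramethyl-1,3,2-dioxaborolan-2-yl)phenoxy]silane | COc1cc(B2OC(C)(C)C(C)(C)O2)ccc1O[Si](C(C)C)(C(C)C)C(C)C | intermediate
12 | (3R,4R,5R)-4-{[(tert-butyldimethylsilyl)oxy]methyl}-3-{3-methoxy-4-[(triisopropylsilyl)oxy]benzyl}-5-{3-methoxy-4-[(triisopropylsilyl)oxy]phenyl}oxolan-2-one (all-cis) | COc1cc(C[C@H]2C(=O)O[C@@H](c3ccc(O[Si](C(C)C)(C(C)C)C(C)C)c(OC)c3)[C@H]2CO[Si](C)(C)C(C)(C)C)ccc1O[Si](C(C)C)(C(C)C)C(C)C | intermediate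
13 | (3R,4R,5R)-4-(hydroxymethyl)-3-{3-methoxy-4-[(triisopropylsilyl)oxy]benzyl}-5-{3-methoxy-4-[(triisopropylsilyl)oxy]phenyl}oxolan-2-one (all-cis, formed in situ) | COc1cc(C[C@H]2C(=O)O[C@@H](c3ccc(O[Si](C(C)C)(C(C)C)C(C)C)c(OC)c3)[C@H]2CO)ccc1O[Si](C(C)C)(C(C)C)C(C)C | intermediate
14 | (3R,4R)-4-[(R)-hydroxy{3-methoxy-4-[(triisopropylsilyl)oxy]phenyl}methyl]-3-{3-methoxy-4-[(triisopropylsilyl)oxy]benzyl}oxolan-2-one | COc1cc(C[C@H]2C(=O)OC[C@@H]2[C@@H](O)c2ccc(O[Si](C(C)C)(C(C)C)C(C)C)c(OC)c2)ccc1O[Si](C(C)C)(C(C)C)C(C)C | intermediate
15 | (3R,4R)-4-[(R)-hydroxy(4-hydroxy-3-methoxyphenyl)methyl]-3-(4-hydroxy-3-methoxybenzyl)oxolan-2-one (5-allohydroxymatairesinol) | COc1cc(C[C@H]2C(=O)OC[C@@H]2[C@@H](O)c2ccc(O)c(OC)c2)ccc1O | target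

## Step count and weak points

Total: 9 steps. Longest linear sequence: 7 steps (steps 2, 3, 4, 5, 7, 8, 9, from 3 and 4 to 15).

Step 5 (key step). The electron-poor, γ-substituted allylboronate and the electron-rich aldehyde may combine too slowly under a weak chiral acid. The uncatalysed, racemic pathway would then compete on warming and erode the enantiomeric purity, while a stronger acid would ionise the new benzylic C7–O bond and isomerise the cis lactone. The fallback moves stereocontrol from the catalyst to a covalently bound auxiliary:
- It sets out from 3. The 8-phenylmenthyl acrylate F1 of the handedness that delivers (4R,5R)-9, made from 8-phenylmenthol (bought or prepared) and acryloyl chloride, replaces 4 in the Baylis–Hillman reaction and gives the 8-phenylmenthyl ester of the hydroxy acrylate F2.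
- Acetylation gives the acetate F3, and CuCl-catalysed borylation with B2pin2 gives the 8-phenylmenthyl ester of the allylboronate F4.
- F4 is added to 2 thermally in toluene, or with Sc(OTf)3 at low temperature. The aryl group of the auxiliary shields one face of the allyl unit; lactonisation (helped by pyridinium p-toluenesulfonate if slow) expels the auxiliary alcohol, which is recovered.
- The sequence returns to the route at 9.

Step 8. The acyl migration may stop short or run back if the all-cis ring is less strained than assumed; the amidine base may begin to epimerise C8′; and loss of a ring A silyl group would open the quinone methide pathway. The fallback replaces the equilibrating shift by hydrolysis and kinetically controlled reclosure. It sets out from 13, which is saponified briefly with LiOH in cold aqueous THF to the seco acid (2R,3R,4R)-4-hydroxy-3-(hydroxymethyl)-2-{3-methoxy-4-[(triisopropylsilyl)oxy]benzyl}-4-{3-methoxy-4-[(triisopropylsilyl)oxy]phenyl}butanoic acid F5. The lactone is then closed through the primary hydroxyl by Mitsunobu lactonisation (PPh3, diisopropyl azodicarboxylate, THF, 0 °C), in which the carboxylate displaces the activated C9 oxygen and C7 is not involved. The sequence returns at 14.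

Step 7. Protonation of the rhodium enolate in an aqueous medium may show poor facial selectivity, and transmetalation of the pinacol boronate without strong base may be slow enough for protodeboronation to compete. The fallback separates C–C bond formation from protonation with a stoichiometric organocopper addition:
- (4-Bromo-2-methoxyphenoxy)triisopropylsilane F6 is made from commercial 4-bromo-2-methoxyphenol and converted with Mg into {3-methoxy-4-[(triisopropylsilyl)oxy]phenyl}magnesium bromide F7.
- With CuBr·SMe2 (20 mol %) in THF at −40 °C, F7 adds to 9 in conjugate fashion and gives the bromomagnesium enolate of the benzylated lactone F8.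
- F8 is quenched at −78 °C with a hindered phenol (2,6-di-tert-butyl-4-methylphenol). Kinetic protonation of lactone enolates from the open face is the established way to cis-α,β-disubstituted butyrolactones.
- The sequence returns at 12.

Step 4. The alkene geometry may erode in the addition–elimination sequence, which would carry the anti adduct and hence the trans lactone into step 5. The fallback builds the allylboronate by a stereoretentive cross-coupling in place of the allylic substitution:
- It sets out from 3. The iodo ylide methyl 2-iodo-2-(triphenylphosphoranylidene)acetate F9, formed in the flask from methyl (triphenylphosphoranylidene)acetate and N-iodosuccinimide, converts 3 in a Wittig reaction into methyl (Z)-4-[(tert-butyldimethylsilyl)oxy]-2-iodobut-2-enoate F10.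
- Pd(PPh3)4-catalysed Negishi coupling of F10 with iodo[(4,4,5,5-tetramethyl-1,3,2-dioxaborolan-2-yl)methyl]zinc F11, from 2-(iodomethyl)-4,4,5,5-tetramethyl-1,3,2-dioxaborolane and Zn dust, installs the CH2B group with retention of geometry.
- The sequence returns at 7 and bypasses 5 and 6.

## Further compounds

F1 | step 5 | 8-phenylmenthyl acrylate (one enantiomer; the structures of F1–F4 do not show the hand of the auxiliary) | CC(C)(c1ccccc1)C1CCC(C)CC1OC(=O)C=C
F2 | step 5 | 8-phenylmenthyl 4-[(tert-butyldimethylsilyl)oxy]-3-hydroxy-2-methylidenebutanoate (carbinol epimers) | CC(C)(c1ccccc1)C1CCC(C)CC1OC(=O)C(=C)C(O)CO[Si](C)(C)C(C)(C)C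
F3 | step 5 | 8-phenylmenthyl 3-acetoxy-4-[(tert-butyldimethylsilyl)oxy]-2-methylidenebutanoate (carbinol epimers) | CC(C)(c1ccccc1)C1CCC(C)CC1OC(=O)C(=C)C(OC(C)=O)CO[Si](C)(C)C(C)(C)C
F4 | step 5 | 8-phenylmenthyl (E)-4-[(tert-butyldimethylsilyl)oxy]-2-[(4,4,5,5-tetramethyl-1,3,2-dioxaborolan-2-yl)methyl]but-2-enoate | CC(C)(c1ccccc1)C1CCC(C)CC1OC(=O)/C(CB2OC(C)(C)C(C)(C)O2)=C/CO[Si](C)(C)C(C)(C)C
F5 | step 8 | (2R,3R,4R)-4-hydroxy-3-(hydroxymethyl)-2-{3-methoxy-4-[(triisopropylsilyl)oxy]benzyl}-4-{3-methoxy-4-[(triisopropylsilyl)oxy]phenyl}butanoic acid | COc1cc(C[C@@H](C(=O)O)[C@H](CO)[C@@H](O)c2ccc(O[Si](C(C)C)(C(C)C)C(C)C)c(OC)c2)ccc1O[Si](C(C)C)(C(C)C)C(C)C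
F6 | step 7 | (4-bromo-2-methoxyphenoxy)triisopropylsilane | COc1cc(Br)ccc1O[Si](C(C)C)(C(C)C)C(C)C
F7 | step 7 | {3-methoxy-4-[(triisopropylsilyl)oxy]phenyl}magnesium bromide | COc1cc([Mg]Br)ccc1O[Si](C(C)C)(C(C)C)C(C)C
F8 | step 7 | bromomagnesium enolate of (4R,5R)-4-{[(tert-butyldimethylsilyl)oxy]methyl}-3-{3-methoxy-4-[(triisopropylsilyl)oxy]benzyl}-5-{3-methoxy-4-[(triisopropylsilyl)oxy]phenyl}oxolan-2-one | Br[Mg]OC1=C(Cc2ccc(O[Si](C(C)C)(C(C)C)C(C)C)c(OC)c2)[C@H](CO[Si](C)(C)C(C)(C)C)[C@H](c2ccc(O[Si](C(C)C)(C(C)C)C(C)C)c(OC)c2)O1
F9 | step 4 | methyl 2-iodo-2-(triphenylphosphoranylidene)acetate | COC(=O)C(I)=P(c1ccccc1)(c1ccccc1)c1ccccc1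
F10 | step 4 | methyl (Z)-4-[(tert-butyldimethylsilyl)oxy]-2-iodobut-2-enoate | COC(=O)/C(I)=C/CO[Si](C)(C)C(C)(C)C
F11 | step 4 | iodo[(4,4,5,5-tetramethyl-1,3,2-dioxaborolan-2-yl)methyl]zinc | I[Zn]CB1OC(C)(C)C(C)(C)O1
A1 | alternative 1 | (E)-3-[3-methoxy-4-(pivaloyloxy)phenyl]prop-2-en-1-yl diazoacetate | [N-]=[N+]=CC(=O)OC/C=C/c1ccc(OC(=O)C(C)(C)C)c(OC)c1
A2 | alternative 1 | (1S,5R,6R)-6-[3-methoxy-4-(pivaloyloxy)phenyl]-3-oxabicyclo[3.1.0]hexan-2-one (aryl exo) | O=C1OC[C@@H]2[C@@H](c3ccc(OC(=O)C(C)(C)C)c(OC)c3)[C@H]12
A3 | alternative 2 | 3-[(R)-[(tert-butyldimethylsilyl)oxy]{3-methoxy-4-[(tert-butyldimethylsilyl)oxy]phenyl}methyl]cyclobutan-1-one | O=C1CC(C1)[C@@H](O[Si](C)(C)C(C)(C)C)c1ccc(O[Si](C)(C)C(C)(C)C)c(OC)c1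
A4 | alternative 2 | (4R)-4-[(R)-[(tert-butyldimethylsilyl)oxy]{3-methoxy-4-[(tert-butyldimethylsilyl)oxy]phenyl}methyl]oxolan-2-one | O=C1C[C@@H]([C@@H](O[Si](C)(C)C(C)(C)C)c2ccc(O[Si](C)(C)C(C)(C)C)c(OC)c2)CO1
A5 | alternative 3 | methyl (R,E)-4-{[(bromomethyl)dimethylsilyl]oxy}-2-{3-methoxy-4-[(tert-butyldimethylsilyl)oxy]benzyl}-4-{3-methoxy-4-[(tert-butyldimethylsilyl)oxy]phenyl}but-2-enoate | COC(=O)/C(Cc1ccc(O[Si](C)(C)C(C)(C)C)c(OC)c1)=C/[C@@H](O[Si](C)(C)CBr)c1ccc(O[Si](C)(C)C(C)(C)C)c(OC)c1
A6 | alternative 3 | methyl 3-{3-methoxy-4-[(tert-butyldimethylsilyl)oxy]phenyl}-2-(trans-5-{3-methoxy-4-[(tert-butyldimethylsilyl)oxy]phenyl}-2,2-dimethyl-1-oxa-2-silacyclopentan-4-yl)propanoate (C7, C8 and C8′ as in the target) | COC(=O)[C@H](Cc1ccc(O[Si](C)(C)C(C)(C)C)c(OC)c1)[C@@H]1C[Si](C)(C)O[C@H]1c1ccc(O[Si](C)(C)C(C)(C)C)c(OC)c1
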